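The route rests on cutting the C4–C4a bond of ring C. In the target, C8 (bearing the chiral chain) sits between O1 and the C7 oxygen, so the ring A phenol that supplies O1 has a single free ortho carbon, the future C4a. Once this oxygen is vinylated as O1–C2, one intramolecular Friedel–Crafts acylation forms C4–C4a and closes the pyranone in the only direction open to it, giving the 8-substituted flavone with no 6-isomer. The precursor is a (Z)-3-aryloxy-3-(4-methoxyphenyl)acrylic acid whose aryloxy ring carries two methoxy groups and the (R)-CH(Ph)CH2CO2tBu chain; it comes from an enantioenriched 4-phenyldihydrocoumarin whose lactone oxygen becomes O1.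

Key step: step 4

Remark: the adduct of step 2 and the acid made from it are drawn as the Z isomers expected from anti addition; any E isomer is carried along, because both geometries converge at the acylium stage of step 4.
Remark: (R)-SEGPHOS is taken to give the R lactone by analogy with coumarins lacking the methoxy groups (these do not change the CIP order at C4); the antipodal ligand is used if a first run shows the opposite sense.

Step 1
Reactants: 1 5,7-dimethoxycoumarin; 2 phenylboronic acid
Product: 3 (R)-5,7-dimethoxy-4-phenylchroman-2-one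
Conditions: Rh(acac)(C2H4)2 (3 mol %), (R)-SEGPHOS (3.3 mol %), 2 (5 equiv), 1,4-dioxane/H2O 10:1, 60 °C
Reagents that add atoms: none
Why: Hayashi–Miyaura asymmetric 1,4-addition, in which the phenylrhodium species carrying (R)-SEGPHOS adds across the C3=C4 bond of the coumarin on one enantioface and water protonates the resulting oxa-π-allylrhodium, so that the ligand sets C4 as R, while the excess of boronic acid offsets protodeboronation and the slower insertion beside the peri 5-methoxy group.

Step 2
Reactants: 3 (R)-5,7-dimethoxy-4-phenylchroman-2-one; 4 methyl 3-(4-methoxyphenyl)propiolate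
Product: 6 methyl (Z)-3-{2-[(R)-3-tert-butoxy-3-oxo-1-phenylpropyl]-3,5-dimethoxyphenoxy}-3-(4-methoxyphenyl)acrylate, via potassium phenoxide 5 (not isolated)
Conditions: KOtBu (1.05 equiv), THF, −20 to 0 °C; then AcOH (0.85 equiv), 4 (1.3 equiv), DMF, 25 to 50 °C; aq. NH4Cl
Reagents that add atoms: potassium tert-butoxide, CC(C)(C)[O-].[K+]
Why: tert-Butoxide opens the aryl lactone by acyl substitution (an E1cB ketene pathway would converge on the same tert-butyl ester) and frees the former ring oxygen as phenoxide 5, which, once most of it is buffered to the phenol, adds in an oxa-Michael reaction to the β-carbon of ynoate 4 while the phenol protonates the vinyl anion, so that no free tert-butoxide builds up, anti addition should favour the Z ester, and the stereocentre, β to the ester and not acidic, stays untouched.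

Step 3
Reactants: 6 methyl (Z)-3-{2-[(R)-3-tert-butoxy-3-oxo-1-phenylpropyl]-3,5-dimethoxyphenoxy}-3-(4-methoxyphenyl)acrylate
Product: 7 (Z)-3-{2-[(R)-3-tert-butoxy-3-oxo-1-phenylpropyl]-3,5-dimethoxyphenoxy}-3-(4-methoxyphenyl)acrylic acid
Conditions: LiOH·H2O (3 equiv), THF/H2O 3:1, 25 to 40 °C; 1 M HCl to pH 3–4, 0 °C
Reagents that add atoms: lithium hydroxide, [Li+].[OH-]
Why: Saponification by acyl substitution at the unhindered methyl ester, with the tert-butyl ester shielded from hydroxide by its bulk, the β-aryl group disfavouring conjugate displacement of the phenoxide, and a mild cold acidification sparing the enol ether and the tert-butyl ester.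

Step 4
Reactants: 7 (Z)-3-{2-[(R)-3-tert-butoxy-3-oxo-1-phenylpropyl]-3,5-dimethoxyphenoxy}-3-(4-methoxyphenyl)acrylic acid
Product: 9 tert-butyl (R)-3-[5,7-dimethoxy-2-(4-methoxyphenyl)-4-oxo-4H-chromen-8-yl]-3-phenylpropanoate, via acyl chloride 8 (not isolated)
Conditions: 1-chloro-N,N,2-trimethylprop-1-en-1-amine (1.05 equiv), CH2Cl2, 0 °C to rt; then 2,6-di-tert-butylpyridine (1.5 equiv), AgOSO2CF3 (1.2 equiv), CH2Cl2 (0.02 M), −40 to 0 °C, dark
Reagents that add atoms: none
Why: The α-chloroenamine converts acid 7 into acyl chloride 8 without liberating acid, and AgOSO2CF3 then removes chloride as AgCl to give an acylium ion that is delocalised as a ketene–oxocarbenium ion over C3, C2, O1 and the anisyl ring. This electrophile attacks the one unsubstituted carbon ortho to the vinylated oxygen, the future C4a, which is activated by O1 and one methoxy group in ortho and by the other methoxy group in para positions, and the hindered pyridine removes the proton of the σ-complex, so the C4–C4a bond and ring C form together. The closest known reaction type is the Ruhemann flavone synthesis, the intramolecular Friedel–Crafts acylation of 3-aryloxycinnamic acids and their chlorides. Ring C closes by six-membered exo attack at the acyl carbon (6-exo-trig counted on the acyl chloride), the arene C4a=C8a bond lying inside the new ring. No stereocentre is created, and the benzylic centre is neither acidic nor cationic under these conditions. The selectivity needed is closure at C4a instead of acylation of a second molecule or of the anisyl ring, and it is secured by the substrate: the other ortho carbon carries the side chain (ipso attack there cannot end in proton loss), the E and Z forms interconvert at the acylium stage because the C2–C3 bond is then largely single, only the Z-like rotamer reaches C4a, and high dilution together with the buffered medium keeps intermolecular acylation and loss of the tert-butyl ester in check.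

Step 5
Reactants: 9 tert-butyl (R)-3-[5,7-dimethoxy-2-(4-methoxyphenyl)-4-oxo-4H-chromen-8-yl]-3-phenylpropanoate
Product: 10 (R)-3-[5,7-dihydroxy-2-(4-hydroxyphenyl)-4-oxo-4H-chromen-8-yl]-3-phenylpropanoic acid
Conditions: BBr3 (10 equiv), CH2Cl2, −78 °C to rt; ice-water; aq. NaOH to pH 12, 0 °C, 10 min, argon; 1 M HCl to pH 3, 0 °C
Reagents that add atoms: none
Why: Lewis acid ether cleavage in which BBr3 coordinates each methoxy oxygen (the 5-methoxy group first, helped by the C4 carbonyl) and bromide removes the methyl groups by SN2 attack, the tert-butyl ester falls by O-alkyl fission, the benzylic stereocentre is not involved, and the short cold alkaline stage reopens any lactone formed between the acid and the 7-OH before careful acidification.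

Compound list
1 | 5,7-dimethoxycoumarin (5,7-dimethoxy-2H-chromen-2-one) | COc1cc(OC)c2ccc(=O)oc2c1 | starting material
2 | phenylboronic acid | OB(O)c1ccccc1 | starting material
3 | (R)-5,7-dimethoxy-4-phenylchroman-2-one | O=C1C[C@H](c2ccccc2)c2c(OC)cc(OC)cc2O1 | intermediate
4 | methyl 3-(4-methoxyphenyl)propiolate | COC(=O)C#Cc1ccc(OC)cc1 | starting material
5 | potassium 2-[(R)-3-tert-butoxy-3-oxo-1-phenylpropyl]-3,5-dimethoxyphenolate | CC(C)(C)OC(=O)C[C@H](c1ccccc1)c1c([O-])cc(OC)cc1OC.[K+] | intermediate
6 | methyl (Z)-3-{2-[(R)-3-tert-butoxy-3-oxo-1-phenylpropyl]-3,5-dimethoxyphenoxy}-3-(4-methoxyphenyl)acrylate | COC(=O)/C=C(\Oc1cc(OC)cc(OC)c1[C@H](CC(=O)OC(C)(C)C)c1ccccc1)c1ccc(OC)cc1 | intermediate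
7 | (Z)-3-{2-[(R)-3-tert-butoxy-3-oxo-1-phenylpropyl]-3,5-dimethoxyphenoxy}-3-(4-methoxyphenyl)acrylic acid | O=C(O)/C=C(\Oc1cc(OC)cc(OC)c1[C@H](CC(=O)OC(C)(C)C)c1ccccc1)c1ccc(OC)cc1 | intermediate
8 | (Z)-3-{2-[(R)-3-tert-butoxy-3-oxo-1-phenylpropyl]-3,5-dimethoxyphenoxy}-3-(4-methoxyphenyl)acryloyl chloride | O=C(Cl)/C=C(\Oc1cc(OC)cc(OC)c1[C@H](CC(=O)OC(C)(C)C)c1ccccc1)c1ccc(OC)cc1 | intermediate
9 | tert-butyl (R)-3-[5,7-dimethoxy-2-(4-methoxyphenyl)-4-oxo-4H-chromen-8-yl]-3-phenylpropanoate | CC(C)(C)OC(=O)C[C@H](c1ccccc1)c1c(OC)cc(OC)c2c(=O)cc(-c3ccc(OC)cc3)oc12 | intermediate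
10 | (R)-3-[5,7-dihydroxy-2-(4-hydroxyphenyl)-4-oxo-4H-chromen-8-yl]-3-phenylpropanoic acid | O=C(O)C[C@H](c1ccccc1)c1c(O)cc(O)c2c(=O)cc(-c3ccc(O)cc3)oc12 | target

Total step count: 5. Longest linear sequence: 5 steps (1 → 3 → 6 → 7 → 9 → 10).

Steps most likely to fail

Step 4. The acylium ion may be lost to acylation of a second molecule (the carbon between the two methoxy groups is also nucleophilic) or to closure on the anisyl ring, or the tert-butyl ester may be cleaved before ring closure. The fallback sets out from 5 and comes back to the route at 9. It makes the C4–C4a bond by a chelation-directed formylation and closes ring C at O1–C2 instead: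
- The opening of 3 with KOtBu is quenched cold with aqueous NH4Cl to give the free phenol tert-butyl (R)-3-(2-hydroxy-4,6-dimethoxyphenyl)-3-phenylpropanoate F1.
- Casnati–Skattebøl ortho-formylation (MgCl2, Et3N, paraformaldehyde, MeCN, 70 °C) can reach only the one free ortho carbon and should give tert-butyl (R)-3-(3-formyl-2-hydroxy-4,6-dimethoxyphenyl)-3-phenylpropanoate F2.
- Excess lithium (4-methoxyphenyl)acetylide (4-ethynylanisole, n-BuLi, THF, −78 °C) should add to the aldehyde to give tert-butyl (3R)-3-{2-hydroxy-3-[1-hydroxy-3-(4-methoxyphenyl)prop-2-yn-1-yl]-4,6-dimethoxyphenyl}-3-phenylpropanoate F3 as a mixture of carbinol epimers.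
- MnO2 (CH2Cl2, rt) should oxidise this to the ynone tert-butyl (R)-3-{2-hydroxy-4,6-dimethoxy-3-[3-(4-methoxyphenyl)prop-2-ynoyl]phenyl}-3-phenylpropanoate F4.
- Et2NH in EtOH should then close ring C by 6-endo-dig oxa-Michael addition through the enaminone, giving 9.

Step 2. Conjugate addition of the ortho-hindered phenoxide to the electron-rich ynoate may be slow, leaving time for relactonisation to 3 and base-induced decay of 4. The fallback sets out from 4 and 5 and comes back at 6. It replaces alkyne addition by vinylic addition–elimination, which needs no proton transfer and therefore no free phenol: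
- 4 is hydrochlorinated (LiCl, AcOH, MeCN, 80 °C) to methyl (Z)-3-chloro-3-(4-methoxyphenyl)acrylate F5.
- Unbuffered 5, made as in step 2, is treated with F5 in DMF at 25 to 60 °C; the ester enolate formed by attack at the β-carbon expels chloride irreversibly, with retention, to give 6.

Step 1. Insertion at C4 beside the peri 5-methoxy group may be slow, so that protodeboronation outruns addition, or enantioface selectivity may be insufficient. The fallback sets out from 1 and 2 and comes back at 3. It brings in the phenyl group without a stereocentre and sets the centre by hydride delivery: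
- Oxidative Heck arylation (Pd(OAc)2, 1,10-phenanthroline, O2, DMF, 80 °C) should give 5,7-dimethoxy-4-phenylcoumarin F6.
- Copper hydride asymmetric conjugate reduction (Cu(OAc)2·H2O, DTBM-SEGPHOS, (EtO)2MeSiH, t-BuOH, toluene, rt) should give 3. The ligand antipode is chosen in a test run for the R lactone.

Further compounds
F1 | step 4 | tert-butyl (R)-3-(2-hydroxy-4,6-dimethoxyphenyl)-3-phenylpropanoate | CC(C)(C)OC(=O)C[C@H](c1ccccc1)c1c(O)cc(OC)cc1OC
F2 | step 4 | tert-butyl (R)-3-(3-formyl-2-hydroxy-4,6-dimethoxyphenyl)-3-phenylpropanoate | CC(C)(C)OC(=O)C[C@H](c1ccccc1)c1c(O)c(C=O)c(OC)cc1OC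
F3 | step 4 | tert-butyl (3R)-3-{2-hydroxy-3-[1-hydroxy-3-(4-methoxyphenyl)prop-2-yn-1-yl]-4,6-dimethoxyphenyl}-3-phenylpropanoate (carbinol epimers) | CC(C)(C)OC(=O)C[C@H](c1ccccc1)c1c(O)c(C(O)C#Cc2ccc(OC)cc2)c(OC)cc1OC
F4 | step 4 | tert-butyl (R)-3-{2-hydroxy-4,6-dimethoxy-3-[3-(4-methoxyphenyl)prop-2-ynoyl]phenyl}-3-phenylpropanoate | CC(C)(C)OC(=O)C[C@H](c1ccccc1)c1c(O)c(C(=O)C#Cc2ccc(OC)cc2)c(OC)cc1OC
F5 | step 2 | methyl (Z)-3-chloro-3-(4-methoxyphenyl)acrylate | COC(=O)/C=C(\Cl)c1ccc(OC)cc1
F6 | step 1 | 5,7-dimethoxy-4-phenylcoumarin | COc1cc(OC)c2c(-c3ccccc3)cc(=O)oc2c1
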